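(The data stem from a simulated flask with made-up constants; the scatter is artificial.)

| flask | starting material | partner | temperature | remark | time |
|---|---|---|---|---|---|
| ash | 4 mM | 1.9 mM | 100 °C | run made earlier |  |
| alpha | 2.0 mM | 1.90 mM | 100 °C |  | 6.0 min |
| epsilon | 2.0 mM | 1.90 mM | 80 °C |  | 6.0 min |
| zeta | 2.0 mM | 1.90 mM | 60 °C |  | 6.0 min |

- ash (time / s: product / %): 10.0: 16.7; 15.0: 19.7; 25.0: 24.6; 40.0: 27.4

(readings scatter by 1 percentage point)

- the best flask by amount of product, in percent of the starting material charged; "all alike" if 1.5 percentage points covers them all (alpha / epsilon / zeta / all alike)
- amount of product at the end, in percent of the starting material charged, alpha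
- amount of product at the end, in percent of the starting material charged, epsilon
- amount of product at the end, in percent of the starting material charged, zeta

- what was read earlier has a scatter of 1 percentage point, one standard deviation
- the earlier runs do not show what temperature does; that part of a forecast is a guess

You put 4 questions to me and want a quick number, and your hunch is that the ash run has hit a ceiling. I read it otherwise. From the first pair of readings to the last pair, the rate of making product falls by a factor 3.21. That factor is larger than the 1.51 that the two reagents give, counted by what product has taken and each to the first power, so I take partner to be leaving by a second way as well. In logarithms, that fall is a power of ten every 39.4 s, so alpha's 6.0 min holds 9.14 such powers, and I treat alpha as over at its end.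

Each flask then comes down to its capture share, the product made per partner charged, which is 0.577 at the last ash reading. From it I take the capture odds, that share over the rest of the partner, a selectivity factor: 1.36. I assume the odds go with the first power of starting material. Alpha, with half the ash charge, then has odds 0.682, share 0.405, and product 38.5% of its starting material. Epsilon and zeta differ from alpha by temperature, which the earlier runs do not show. I guess better odds and slower runs on cooling, but these pull opposite ways and I have no size for either, so zeta as best is a bare guess, and I put no figure on it.

The forecast gives 38%, 52% and 44% for alpha, epsilon and zeta, and says: “Epsilon is the likely best, though not certain.”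

The flasks give 30.1%, 46.3% and 50.3%, and the best is zeta.

    starting material + partner → product, rate k1*[starting material]^1.5*[partner] (k = 250 M⁻¹·⁵ s⁻¹, Ea = 40.0 kJ mol⁻¹)
    partner → decomposed reagent (k = 0.0370 s⁻¹, Ea = 91.0 kJ mol⁻¹)
    (constants at 100 °C)

In epsilon, the path to decomposed reagent uses partner at 0.65 of the rate of the product path at the start, and at 1.1 times that rate at 0.878 min. At 6.00 min, 1.21% of epsilon's partner is left and its capture share is 0.487. Alpha's share is 0.317, its odds 0.464, and against the ash 1.36 that reads as a power of 1.56 in starting material. Carried to epsilon's neighbour with 3.4 mM of starting material, epsilon's odds 0.950 become 2.17, which means product 38.3%; the computed flask gives 39.2%.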